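**Retrosynthetic overview**
1. Target acid 10 ⇐ benzyl ester 9 by hydrogenolysis as the last step.
2. 2'-OMe of 9 ⇐ neutral Mitsunobu O-methylation of the chelated 2'-OH of depside 8, so the depside bond itself blocks the 4'-OH.
3. Depside C(=O)–OAr bond of 8 ⇐ Steglich coupling of keto acid 5 with the free 4-OH of benzyl olivetolate 7.
4. Keto acid 5 ⇐ benzylic dianion of 2,4-dimethoxy-6-methylbenzoic acid 1 + Weinreb amide 2; ester 7 ⇐ olivetolic acid 6 + BnBr.
5. No ring is formed (both benzene rings are bought) and there is no stereocentre to set.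

Assumption: the target SMILES has no stereocentre, so "single enantiomer" needs no stereocontrol; 1, 2 and 6 are taken as catalogue chemicals.

**Route**

Step 1
Reactants: 1 2,4-dimethoxy-6-methylbenzoic acid; 2 N-methoxy-N-methylhexanamide
Product: 5 2,4-dimethoxy-6-(2-oxoheptyl)benzoic acid, via dilithio dianion 3 (not isolated), via lithium hemiaminal adduct 4 (not isolated)
Conditions: LDA (2.2 equiv, commercial solution), THF, −78 → 0 °C; then 2 (1.1 equiv), −78 → 0 °C; cold 1 M HCl quench, extraction without heating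
Reagents that add atoms: none
Why: Lateral (benzylic) lithiation of the lithium carboxylate gives dianion 3, which is C-acylated once by the Weinreb amide because chelated adduct 4 only collapses to the ketone on acidic quench (Weinreb ketone synthesis); no stereocentre is formed.

Step 2
Reactants: 6 olivetolic acid (2,4-dihydroxy-6-pentylbenzoic acid)
Product: 7 benzyl 2,4-dihydroxy-6-pentylbenzoate
Conditions: BnBr (1.05 equiv), KHCO3 (1.2 equiv), DMF, rt
Reagents that add atoms: benzyl bromide, BrCc1ccccc1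
Why: KHCO3 deprotonates only the carboxylic acid, so SN2 alkylation of the carboxylate gives the benzyl ester and leaves both phenols free; room temperature avoids decarboxylation.

Step 3
Reactants: 5 2,4-dimethoxy-6-(2-oxoheptyl)benzoic acid; 7 benzyl 2,4-dihydroxy-6-pentylbenzoate
Product: 8 benzyl 4-{[2,4-dimethoxy-6-(2-oxoheptyl)benzoyl]oxy}-2-hydroxy-6-pentylbenzoate
Conditions: DCC (1.1 equiv), DMAP (0.1 equiv), CH2Cl2, 0 °C → rt
Reagents that add atoms: none
Why: Steglich esterification; the 2-OH of 7 is hydrogen-bonded to its ester carbonyl and unreactive, so only the 4-OH is acylated, and the near-neutral conditions limit enol-lactonisation of the keto acid.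

Step 4
Reactants: 8 benzyl 4-{[2,4-dimethoxy-6-(2-oxoheptyl)benzoyl]oxy}-2-hydroxy-6-pentylbenzoate
Product: 9 benzyl 4-{[2,4-dimethoxy-6-(2-oxoheptyl)benzoyl]oxy}-2-methoxy-6-pentylbenzoate
Conditions: MeOH (3 equiv), PPh3 (1.5 equiv), DIAD (1.5 equiv), THF, 0 °C → rt
Reagents that add atoms: methanol, CO
Why: Mitsunobu etherification; the salicylate-type 2'-OH (pKa about 10) is acidic enough to be O-methylated under neutral conditions, which spare the enolisable ketone and the base-labile aryl ester.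

Step 5
Reactants: 9 benzyl 4-{[2,4-dimethoxy-6-(2-oxoheptyl)benzoyl]oxy}-2-methoxy-6-pentylbenzoate
Product: 10 4-{[2,4-dimethoxy-6-(2-oxoheptyl)benzoyl]oxy}-2-methoxy-6-pentylbenzoic acid (target, CNP0169128.0)
Conditions: H2 (1 atm), 10% Pd/C, EtOAc, rt
Reagents that add atoms: none
Why: Catalytic hydrogenolysis cleaves only the benzylic C–O bond of the benzyl ester; the depside aryl ester, the ArCH2–C(=O) ketone and the methyl ethers are inert.

**Compound list**
1 | 2,4-dimethoxy-6-methylbenzoic acid | Cc1cc(OC)cc(OC)c1C(=O)O | starting material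
2 | N-methoxy-N-methylhexanamide | CCCCCC(=O)N(C)OC | starting material
3 | dilithio dianion of 1, lithium 2-(lithiomethyl)-4,6-dimethoxybenzoate (not isolated) | [Li+].[Li+].[CH2-]c1cc(OC)cc(OC)c1C(=O)[O-] | intermediate
4 | dilithium salt of the tetrahedral adduct, 2-{2-[methoxy(methyl)amino]-2-oxidoheptyl}-4,6-dimethoxybenzoate (not isolated) | [Li+].[Li+].CCCCCC([O-])(Cc1cc(OC)cc(OC)c1C(=O)[O-])N(C)OC | intermediate
5 | 2,4-dimethoxy-6-(2-oxoheptyl)benzoic acid | CCCCCC(=O)Cc1cc(OC)cc(OC)c1C(=O)O | intermediate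
6 | olivetolic acid (2,4-dihydroxy-6-pentylbenzoic acid) | CCCCCc1cc(O)cc(O)c1C(=O)O | starting material
7 | benzyl 2,4-dihydroxy-6-pentylbenzoate | CCCCCc1cc(O)cc(O)c1C(=O)OCc1ccccc1 | intermediate
8 | benzyl 4-{[2,4-dimethoxy-6-(2-oxoheptyl)benzoyl]oxy}-2-hydroxy-6-pentylbenzoate | CCCCCC(=O)Cc1cc(OC)cc(OC)c1C(=O)Oc1cc(CCCCC)c(C(=O)OCc2ccccc2)c(O)c1 | intermediate
9 | benzyl 4-{[2,4-dimethoxy-6-(2-oxoheptyl)benzoyl]oxy}-2-methoxy-6-pentylbenzoate | CCCCCC(=O)Cc1cc(OC)cc(OC)c1C(=O)Oc1cc(CCCCC)c(C(=O)OCc2ccccc2)c(OC)c1 | intermediate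
10 | 4-{[2,4-dimethoxy-6-(2-oxoheptyl)benzoyl]oxy}-2-methoxy-6-pentylbenzoic acid (achiral) | CCCCCC(=O)Cc1cc(OC)cc(OC)c1C(=O)Oc1cc(CCCCC)c(C(=O)O)c(OC)c1 | target

**Step count**
Total steps: 5. Longest linear sequence: 4 steps (1 → 5 → 8 → 9 → 10, or 6 → 7 → 8 → 9 → 10).

**Steps most likely to fail, with fallbacks**

Step 1 (the carboxylate dianion may form incompletely or be quenched by the α-protons of the amide). The fallback sets out from 1 and comes back at 5. Acid 1 is esterified (MeI, K2CO3, DMF) to methyl 2,4-dimethoxy-6-methylbenzoate F1. The ester-stabilised toluate anion of F1 (LDA, THF, −78 °C) is acylated with 2 to give methyl 2,4-dimethoxy-6-(2-oxoheptyl)benzoate F2. F2 is saponified (KOH, aq. EtOH, 70 °C, then cold acidification) to 5.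

Step 3 (the activated keto acid may close onto its own ketone oxygen to give an isocoumarin, or rearrange to the N-acylurea, instead of acylating the phenol). The fallback sets out from 5 and comes back at 8. The ketone is masked first (ethane-1,2-dithiol, BF3·OEt2, CH2Cl2) as 2,4-dimethoxy-6-[(2-pentyl-1,3-dithiolan-2-yl)methyl]benzoic acid F3. F3 is coupled with 7 (DCC, DMAP, CH2Cl2) to benzyl 4-({2,4-dimethoxy-6-[(2-pentyl-1,3-dithiolan-2-yl)methyl]benzoyl}oxy)-2-hydroxy-6-pentylbenzoate F4. The dithiolane is then removed without oxidant or heavy metal (MeI, CaCO3, MeCN–H2O, 40 °C) to give 8.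

Step 4 (the chelated, hindered 2'-OH may be too sluggish in the Mitsunobu reaction, and basic alkylation would endanger the keto aryl ester). The fallback sets out from 7 and comes back at 9, so the methyl group is in place before the depside bond is made. The free 4-OH of 7 is silylated selectively (TIPSCl, imidazole, DMF, 0 °C) to benzyl 2-hydroxy-6-pentyl-4-[(triisopropylsilyl)oxy]benzoate F5. The chelated OH is methylated (MeI, K2CO3, acetone, reflux) to benzyl 2-methoxy-6-pentyl-4-[(triisopropylsilyl)oxy]benzoate F6. Desilylation (TBAF, AcOH, THF, 0 °C) gives benzyl 4-hydroxy-2-methoxy-6-pentylbenzoate F7. F7 is coupled with 5 (DCC, DMAP, CH2Cl2) to give 9 directly.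

**Further compounds**
F1 | step 1 | methyl 2,4-dimethoxy-6-methylbenzoate | COC(=O)c1c(C)cc(OC)cc1OC
F2 | step 1 | methyl 2,4-dimethoxy-6-(2-oxoheptyl)benzoate | CCCCCC(=O)Cc1cc(OC)cc(OC)c1C(=O)OC
F3 | step 3 | 2,4-dimethoxy-6-[(2-pentyl-1,3-dithiolan-2-yl)methyl]benzoic acid | CCCCCC1(Cc2cc(OC)cc(OC)c2C(=O)O)SCCS1
F4 | step 3 | benzyl 4-({2,4-dimethoxy-6-[(2-pentyl-1,3-dithiolan-2-yl)methyl]benzoyl}oxy)-2-hydroxy-6-pentylbenzoate | CCCCCC1(Cc2cc(OC)cc(OC)c2C(=O)Oc2cc(CCCCC)c(C(=O)OCc3ccccc3)c(O)c2)SCCS1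
F5 | step 4 | benzyl 2-hydroxy-6-pentyl-4-[(triisopropylsilyl)oxy]benzoate | CCCCCc1cc(O[Si](C(C)C)(C(C)C)C(C)C)cc(O)c1C(=O)OCc1ccccc1
F6 | step 4 | benzyl 2-methoxy-6-pentyl-4-[(triisopropylsilyl)oxy]benzoate | CCCCCc1cc(O[Si](C(C)C)(C(C)C)C(C)C)cc(OC)c1C(=O)OCc1ccccc1
F7 | step 4 | benzyl 4-hydroxy-2-methoxy-6-pentylbenzoate | CCCCCc1cc(O)cc(OC)c1C(=O)OCc1ccccc1
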